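Everything rests on cutting ring B, the hexasubstituted arene fused to the lactol. Its free phenol oxygen and its diaryl-ether oxygen sit para to each other. The two ring carbons between them carry the lactone C=O carbon and the lactol CH. This pattern maps onto a 2-silyloxyfuran plus a 4,4-dialkoxybut-2-ynoate. One cycloaddition/ring-opening forges two ring C–C bonds, places all six substituents and leaves only the future ether oxygen as free OH. The precursor is a tetronate-derived furan with OTBS at C2, CH2OTBS at C3 and OBn at C4, so the ester oxygen and the hydroxymethyl oxygen can be freed separately. Fluoride displacement on ring A, lactonization, acid unmasking and crystallization-driven deracemization follow.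

Key step: step 6

Assumption: the lactol carbon is a hemiacylal centre that racemizes in solution by ring–chain tautomerism (hydroxyphthalide ⇌ 2-formylbenzoic acid), so "single enantiomer" is taken to mean the crystalline (S)-solid, set in the last step; which host enantiomer selects (S) must be found by trial.

Step 1
Reactants: 1 tetronic acid (4-hydroxyfuran-2(5H)-one)
Product: 2 4-(benzyloxy)furan-2(5H)-one
Conditions: BnOH, PPh3, DIAD, THF, 0 °C to rt
Reagents that add atoms: benzyl alcohol, OCc1ccccc1
Why: Mitsunobu reaction; the acidic enol OH of 1 is alkylated on oxygen by the activated alcohol, which avoids the C3-alkylation that benzyl halides and base can give.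

Step 2
Reactants: 2 4-(benzyloxy)furan-2(5H)-one
Product: 3 4-(benzyloxy)-3-iodofuran-2(5H)-one
Conditions: NIS, TFA (cat.), MeCN, rt, dark
Reagents that add atoms: N-iodosuccinimide, O=C1CCC(=O)N1I
Why: Electrophilic iodination (addition–elimination) at C3, the nucleophilic β-carbon of the enol ether and the only vinylic C–H of 2.

Step 3
Reactants: 3 4-(benzyloxy)-3-iodofuran-2(5H)-one; 4 (tributylstannyl)methanol
Product: 5 4-(benzyloxy)-3-(hydroxymethyl)furan-2(5H)-one
Conditions: Pd(PPh3)4 (5 mol %), 1,4-dioxane, 90 °C
Reagents that add atoms: none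
Why: Stille coupling; hydroxymethyl transfer from tin to vinyl and aryl halides under zerovalent palladium is established, and it installs the C3 carbon without an ester enolate that could expel a β-alkoxide.

Step 4
Reactants: 5 4-(benzyloxy)-3-(hydroxymethyl)furan-2(5H)-one
Product: 7 4-(benzyloxy)-2-(tert-butyldimethylsilyloxy)-3-[(tert-butyldimethylsilyloxy)methyl]furan, via O-silylated butenolide 6 (not isolated)
Conditions: TBSOTf (2.3 equiv), Et3N (3.5 equiv), CH2Cl2, 0 °C; pentane extraction, used crude
Reagents that add atoms: tert-butyldimethylsilyl triflate, CC(C)(C)[Si](C)(C)OS(=O)(=O)C(F)(F)F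
Why: Soft enolization with silyl triflate and amine; the alcohol is silylated first, then O-silylation of the lactone carbonyl and loss of a C5 proton give the aromatic 2-silyloxyfuran, as known for alkyl tetronates.

Step 5
Reactants: 8 3,3-diethoxyprop-1-yne; 9 methyl chloroformate
Product: 11 methyl 4,4-diethoxybut-2-ynoate, via lithium acetylide 10 (not isolated)
Conditions: n-BuLi, THF, −78 °C; then 9, −78 to 0 °C
Reagents that add atoms: none
Why: Acylation of a lithium acetylide with a chloroformate; the acetal is inert to n-BuLi.

Step 6
Reactants: 7 4-(benzyloxy)-2-(tert-butyldimethylsilyloxy)-3-[(tert-butyldimethylsilyloxy)methyl]furan; 11 methyl 4,4-diethoxybut-2-ynoate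
Product: 13 methyl 4-(benzyloxy)-6-(tert-butyldimethylsilyloxy)-5-[(tert-butyldimethylsilyloxy)methyl]-2-(diethoxymethyl)-3-hydroxybenzoate, via oxa-bridged cycloadduct 12 (not isolated)
Conditions: 11 (1.5 equiv), PhMe (1 M), 90 °C, sealed tube, Ar; Et3N-washed SiO2
Reagents that add atoms: none
Why: Furan 7, a cyclic silyl ketene acetal reinforced by the C4 benzyloxy group, and the electron-poor alkyne 11 combine in a normal-demand, probably asynchronous [4+2] cycloaddition across furan C2 and C5 to give the oxa-bridged diene 12. In 12 the C–O bond at the silyloxy-bearing bridgehead ionizes with help from the silyloxy oxygen, and loss of the proton at the other bridgehead aromatizes the ring, so the former furan oxygen ends as the free phenol of 13. The closest known reaction type is the Diels–Alder/ring-opening benzannulation of 2-alkoxy- and 2-silyloxyfurans with acetylenic esters, which gives hydroquinone monoethers. The new carbocycle is closed intermolecularly by two suprafacial C–C bond formations (furan C5 to the acetal-bearing alkyne carbon, furan C2 to the ester-bearing one), and the bridgehead stereocentres of racemic 12 vanish on aromatization, so no stereocontrol is needed. The step needs orientational selectivity, secured because C5 carries the largest HOMO coefficient (pushed by both oxygen donors) and the alkyne carbon β to the ester carries the largest LUMO coefficient. It also needs one-directional opening, secured because only the C2 bridgehead can form an oxygen-stabilized cation, which leaves the silyl group on the oxygen next to the ester.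

Step 7
Reactants: 14 3-fluoro-5-methylphenol
Product: 15 4-bromo-3-fluoro-5-methylphenol
Conditions: NBS, MeCN, 0 °C
Reagents that add atoms: N-bromosuccinimide, O=C1CCC(=O)N1Br
Why: Electrophilic aromatic bromination; NBS in MeCN attacks para to the phenol OH, a position also activated by the adjacent F and CH3 groups.

Step 8
Reactants: 15 4-bromo-3-fluoro-5-methylphenol
Product: 16 2-bromo-1-fluoro-5-(methoxymethoxy)-3-methylbenzene
Conditions: MOMCl, i-Pr2NEt, CH2Cl2, 0 °C to rt
Reagents that add atoms: chloromethyl methyl ether, COCCl
Why: Williamson-type O-alkylation gives the MOM ether, a base-stable metalation director that is removed in the final acid step.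

Step 9
Reactants: 16 2-bromo-1-fluoro-5-(methoxymethoxy)-3-methylbenzene
Product: 18 3-bromo-2-fluoro-6-(methoxymethoxy)-4-methylbenzaldehyde, via aryllithium 17 (not isolated)
Conditions: LiN(iPr)2, THF, −78 °C; DMF; AcOH quench
Reagents that add atoms: N,N-dimethylformamide, CN(C)C=O
Why: Directed ortho-metalation; the C–H flanked by F and OMOM is by far the most acidic, lithium diisopropylamide does not exchange the aryl bromide at −78 °C, and DMF formylates the aryllithium.

Step 10
Reactants: 18 3-bromo-2-fluoro-6-(methoxymethoxy)-4-methylbenzaldehyde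
Product: 19 benzyl 2-fluoro-3-formyl-4-(methoxymethoxy)-6-methylbenzoate
Conditions: CO (balloon), BnOH (3 equiv), Pd(OAc)2 (3 mol %), Xantphos (6 mol %), Et3N, PhMe, 85 °C
Reagents that add atoms: carbon monoxide, [C-]#[O+]; benzyl alcohol, OCc1ccccc1
Why: Palladium-catalysed (Heck-type) alkoxycarbonylation of an aryl bromide; in toluene with an amine base benzyl alcohol is too weak a nucleophile to displace the fluoride.

Step 11
Reactants: 13 ring B phenol; 19 benzyl 2-fluoro-3-formyl-4-(methoxymethoxy)-6-methylbenzoate
Product: 21 benzyl 2-[6-(benzyloxy)-5-[(tert-butyldimethylsilyloxy)methyl]-2-(diethoxymethyl)-4-hydroxy-3-(methoxycarbonyl)phenoxy]-3-formyl-4-(methoxymethoxy)-6-methylbenzoate, via bis-silyl diaryl ether 20 (not isolated)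
Conditions: 19 (0.95 equiv), Cs2CO3, DMF, 50 °C, Ar; then H2O (10 vol %), rt
Reagents that add atoms: none
Why: Nucleophilic aromatic substitution (addition–elimination); the C–F carbon of 19 is flanked by formyl and ester groups that stabilize the Meisenheimer adduct, the only free OH of 13 is the nucleophile, and wet carbonate helped by the liberated fluoride then strips the phenolic but not the alkyl silyl ether, a known chemoselective cleavage.

Step 12
Reactants: 21 diaryl ether
Product: 22 2-[5-[(tert-butyldimethylsilyloxy)methyl]-2-(diethoxymethyl)-4,6-dihydroxy-3-(methoxycarbonyl)phenoxy]-3-formyl-4-(methoxymethoxy)-6-methylbenzoic acid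
Conditions: H2 (1 atm), Pd/C (10 wt %), EtOAc, rt, stopped after two equivalents of H2; used crude
Reagents that add atoms: none
Why: Catalytic hydrogenolysis cleaves the benzyl ester and the aryl benzyl ether together, whereas the doubly ortho-substituted aldehyde and the acetal and silyl ether on the fully substituted ring react much more slowly.

Step 13
Reactants: 22 seco acid
Product: 23 methyl 9-[(tert-butyldimethylsilyloxy)methyl]-6-(diethoxymethyl)-4-formyl-8-hydroxy-3-(methoxymethoxy)-1-methyl-11-oxo-11H-dibenzo[b,e][1,4]dioxepine-7-carboxylate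
Conditions: DCC, DMAP (cat.), CH2Cl2 (2 mM), rt
Reagents that add atoms: none
Why: Steglich-type carbodiimide lactonization at high dilution closes the seven-membered depsidone ring through the phenol next to the ether oxygen, since the other phenol is hydrogen-bonded to its ortho ester and lies para to the ether, out of reach of the acid.

Step 14
Reactants: 23 protected depsidone
Product: 25 racemic salazinic acid, via open formyl ester 24 (not isolated)
Conditions: 2 M aq H2SO4–1,4-dioxane (1:3), 50 °C; product precipitated with water
Reagents that add atoms: water, O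
Why: Acid hydrolysis removes the MOM, silyl and acetal groups, and in 24 the hydrate of the new formyl group attacks the neighbouring methyl ester (neighbouring-group participation, 5-exo-trig) to give the hydroxyphthalide as a racemate, while the hindered aryl ester of the depsidone survives.

Step 15
Reactants: 25 racemic salazinic acid; 26 trans-2,2-dimethyl-α,α,α',α'-tetraphenyl-1,3-dioxolane-4,5-dimethanol (TADDOL, enantiomer selecting the (S)-lactol)
Product: 28 (S)-salazinic acid (CNP0166154.1), via host–guest crystal 27 (not isolated)
Conditions: 26 (1 equiv), AcOH (cat.), acetone–PhMe slurry, 45 °C ↔ 10 °C cycles; filter; host leached with Et2O, −20 °C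
Reagents that add atoms: none
Why: Proposed new method: in solution the lactol carbon of 25 inverts by acid-catalysed ring-opening to the achiral 2-formylbenzoic acid tautomer, so if one enantiomer is drained from this equilibrium as the less soluble hydrogen-bonded host–guest crystal 27, the whole batch should funnel into it, the (S)-centre being set by the chiral diol host and then frozen in the solid when the host is leached with a cold aprotic solvent that does not dissolve 28; the closest known reaction types are crystallization-induced diastereomer transformation and cocrystallization-driven deracemization of configurationally labile ketones and cyanohydrins, not yet shown for hydroxyphthalides.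

Compound list
1 | tetronic acid (4-hydroxyfuran-2(5H)-one) | O=C1C=C(O)CO1 | starting material
2 | 4-(benzyloxy)furan-2(5H)-one | O=C1C=C(OCc2ccccc2)CO1 | intermediate
3 | 4-(benzyloxy)-3-iodofuran-2(5H)-one | O=C1OCC(OCc2ccccc2)=C1I | intermediate
4 | (tributylstannyl)methanol | CCCC[Sn](CCCC)(CCCC)CO | starting material
5 | 4-(benzyloxy)-3-(hydroxymethyl)furan-2(5H)-one | O=C1OCC(OCc2ccccc2)=C1CO | intermediate
6 | 4-(benzyloxy)-3-[(tert-butyldimethylsilyloxy)methyl]furan-2(5H)-one | O=C1OCC(OCc2ccccc2)=C1CO[Si](C)(C)C(C)(C)C | intermediate
7 | 4-(benzyloxy)-2-(tert-butyldimethylsilyloxy)-3-[(tert-butyldimethylsilyloxy)methyl]furan | CC(C)(C)[Si](C)(C)OCc1c(OCc2ccccc2)coc1O[Si](C)(C)C(C)(C)C | intermediate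
8 | 3,3-diethoxyprop-1-yne | C#CC(OCC)OCC | starting material
9 | methyl chloroformate | COC(=O)Cl | starting material
10 | lithium 3,3-diethoxyprop-1-yn-1-ide | [Li]C#CC(OCC)OCC | intermediate
11 | methyl 4,4-diethoxybut-2-ynoate | CCOC(OCC)C#CC(=O)OC | intermediate
12 | methyl 5-(benzyloxy)-1-(tert-butyldimethylsilyloxy)-6-[(tert-butyldimethylsilyloxy)methyl]-3-(diethoxymethyl)-7-oxabicyclo[2.2.1]hepta-2,5-diene-2-carboxylate (racemic) | COC(=O)C1=C(C(OCC)OCC)C2OC1(O[Si](C)(C)C(C)(C)C)C(CO[Si](C)(C)C(C)(C)C)=C2OCc1ccccc1 | intermediate
13 | methyl 4-(benzyloxy)-6-(tert-butyldimethylsilyloxy)-5-[(tert-butyldimethylsilyloxy)methyl]-2-(diethoxymethyl)-3-hydroxybenzoate | COC(=O)c1c(C(OCC)OCC)c(O)c(OCc2ccccc2)c(CO[Si](C)(C)C(C)(C)C)c1O[Si](C)(C)C(C)(C)C | intermediate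
14 | 3-fluoro-5-methylphenol | Cc1cc(O)cc(F)c1 | starting material
15 | 4-bromo-3-fluoro-5-methylphenol | Cc1cc(O)cc(F)c1Br | intermediate
16 | 2-bromo-1-fluoro-5-(methoxymethoxy)-3-methylbenzene | COCOc1cc(C)c(Br)c(F)c1 | intermediate
17 | [3-bromo-2-fluoro-6-(methoxymethoxy)-4-methylphenyl]lithium | COCOc1cc(C)c(Br)c(F)c1[Li] | intermediate
18 | 3-bromo-2-fluoro-6-(methoxymethoxy)-4-methylbenzaldehyde | COCOc1cc(C)c(Br)c(F)c1C=O | intermediate
19 | benzyl 2-fluoro-3-formyl-4-(methoxymethoxy)-6-methylbenzoate | COCOc1cc(C)c(C(=O)OCc2ccccc2)c(F)c1C=O | intermediate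
20 | benzyl 2-[6-(benzyloxy)-4-(tert-butyldimethylsilyloxy)-5-[(tert-butyldimethylsilyloxy)methyl]-2-(diethoxymethyl)-3-(methoxycarbonyl)phenoxy]-3-formyl-4-(methoxymethoxy)-6-methylbenzoate | COCOc1cc(C)c(C(=O)OCc2ccccc2)c(Oc2c(OCc3ccccc3)c(CO[Si](C)(C)C(C)(C)C)c(O[Si](C)(C)C(C)(C)C)c(C(=O)OC)c2C(OCC)OCC)c1C=O | intermediate
21 | benzyl 2-[6-(benzyloxy)-5-[(tert-butyldimethylsilyloxy)methyl]-2-(diethoxymethyl)-4-hydroxy-3-(methoxycarbonyl)phenoxy]-3-formyl-4-(methoxymethoxy)-6-methylbenzoate | COCOc1cc(C)c(C(=O)OCc2ccccc2)c(Oc2c(OCc3ccccc3)c(CO[Si](C)(C)C(C)(C)C)c(O)c(C(=O)OC)c2C(OCC)OCC)c1C=O | intermediate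
22 | 2-[5-[(tert-butyldimethylsilyloxy)methyl]-2-(diethoxymethyl)-4,6-dihydroxy-3-(methoxycarbonyl)phenoxy]-3-formyl-4-(methoxymethoxy)-6-methylbenzoic acid | COCOc1cc(C)c(C(=O)O)c(Oc2c(O)c(CO[Si](C)(C)C(C)(C)C)c(O)c(C(=O)OC)c2C(OCC)OCC)c1C=O | intermediate
23 | methyl 9-[(tert-butyldimethylsilyloxy)methyl]-6-(diethoxymethyl)-4-formyl-8-hydroxy-3-(methoxymethoxy)-1-methyl-11-oxo-11H-dibenzo[b,e][1,4]dioxepine-7-carboxylate | Cc1cc(OCOC)c(C=O)c2c1C(=O)Oc1c(CO[Si](C)(C)C(C)(C)C)c(O)c(C(=O)OC)c(C(OCC)OCC)c1O2 | intermediate
24 | methyl 4,6-diformyl-3,8-dihydroxy-9-(hydroxymethyl)-1-methyl-11-oxo-11H-dibenzo[b,e][1,4]dioxepine-7-carboxylate | Cc1cc(O)c(C=O)c2c1C(=O)Oc1c(CO)c(O)c(C(=O)OC)c(C=O)c1O2 | intermediate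
25 | racemic salazinic acid | Cc1cc(O)c(C=O)c2c1C(=O)Oc1c(CO)c(O)c3c(c1O2)C(O)OC3=O | intermediate
26 | TADDOL, recoverable chiral host (one enantiomer; the SMILES of 26 and 27 omit its stereocentres) | CC1(C)OC(C(O1)C(O)(c1ccccc1)c1ccccc1)C(O)(c1ccccc1)c1ccccc1 | starting material
27 | 1:1 host–guest crystal of (S)-salazinic acid and TADDOL | Cc1cc(O)c(C=O)c2c1C(=O)Oc1c(CO)c(O)c3c(c1O2)[C@@H](O)OC3=O.CC1(C)OC(C(O1)C(O)(c1ccccc1)c1ccccc1)C(O)(c1ccccc1)c1ccccc1 | intermediate
28 | (S)-salazinic acid (CNP0166154.1) | Cc1cc(O)c(C=O)c2c1C(=O)Oc1c(CO)c(O)c3c(c1O2)[C@@H](O)OC3=O | target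

Total step count: 15. Longest linear sequence: 10 steps (1–4, 6, 11–15).

Steps most likely to fail

Step 15. The sparingly soluble racemic lattice of 25 may outcompete growth of the host–guest crystal. The host may discriminate poorly between the two lactol configurations. The solid may also re-equilibrate while the host is leached. The fallback uses known chemistry and sets out from 25. The racemate is resolved by sub-ambient preparative chromatography on an immobilized polysaccharide chiral stationary phase with an aprotic eluent, as practised for stereolabile hemiaminals and hemiacetals. The (S)-fraction is run directly into cold antisolvent and filtered, which returns to the route at 28. The (R)-fraction is warmed with a trace of AcOH to re-equilibrate and is injected again. New compounds on this path: none F0.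

Step 6. The reaction may stall after conjugate addition without ring closure. The furan may decay thermally before it reacts with the hindered, singly activated alkyne. The silyl group may wander between the two hydroquinone oxygens, although step 11 strips the phenolic silyl group anyway. The fallback replaces the thermal cycloaddition by an anionic Michael–Dieckmann annulation that forms the same two bonds, and it sets out from 5 and 11. Compound 5 is silylated on the alcohol only (TBSCl, imidazole, DMF) to give 6, now isolated. Lithium diisopropylamide (THF, −78 °C) removes a C5 proton, and the furanolate adds through C5 to the β-carbon of 11. The resulting allenolate attacks the lactone carbonyl and opens the lactone. Tautomerization should then give methyl 4-(benzyloxy)-5-[(tert-butyldimethylsilyloxy)methyl]-2-(diethoxymethyl)-3,6-dihydroxybenzoate F1. Handled under argon, F1 is arylated with 19 under the conditions of step 11 at its non-chelated, more nucleophilic phenoxide, and this returns to the route at 21.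

Step 11. Addition to the crowded C–F carbon may be slow. The phenoxide may attack the benzyl ester instead. Early loss of the phenolic silyl group may open the way to arylation at the second oxygen. The fallback reverses the order of etherification and carbonylation and sets out from 13 and 18. In 18 the fluoride is activated by the ortho formyl group and by the inductive pull of the ortho bromine, and no ester is present. Substitution (Cs2CO3, DMF, then water) should give methyl 4-(benzyloxy)-3-[2-bromo-6-formyl-5-(methoxymethoxy)-3-methylphenoxy]-5-[(tert-butyldimethylsilyloxy)methyl]-2-(diethoxymethyl)-6-hydroxybenzoate F2. Alkoxycarbonylation of F2 (CO, BnOH, Pd(OAc)2, Xantphos, Et3N, PhMe) then installs the benzyl ester and returns to the route at 21.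

Further compounds
F0 | step 15 | none | none
F1 | step 6 | methyl 4-(benzyloxy)-5-[(tert-butyldimethylsilyloxy)methyl]-2-(diethoxymethyl)-3,6-dihydroxybenzoate | COC(=O)c1c(C(OCC)OCC)c(O)c(OCc2ccccc2)c(CO[Si](C)(C)C(C)(C)C)c1O
F2 | step 11 | methyl 4-(benzyloxy)-3-[2-bromo-6-formyl-5-(methoxymethoxy)-3-methylphenoxy]-5-[(tert-butyldimethylsilyloxy)methyl]-2-(diethoxymethyl)-6-hydroxybenzoate | COCOc1cc(C)c(Br)c(Oc2c(OCc3ccccc3)c(CO[Si](C)(C)C(C)(C)C)c(O)c(C(=O)OC)c2C(OCC)OCC)c1C=O
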